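## Retrosynthetic overview

1. Daphnodorin C ⇐ global hydrogenolysis of protected spiro compound 21 ⇐ closure of the dihydrofuran (spiro carbon, C-8 and C-7 of flavan ring A, O-7, CHAr) by forming the C(spiro)–CH(Ar) bond in hemiketal 17, whose O-7 "protecting group" is a 4-(benzyloxy)benzyl ether that becomes the CHAr carbon with its aryl ring.
2. Enabling feature: the spiro carbon is at once a cation-stabilised benzylic, α-oxy carbon on the phloroglucinol-type ring A (an ionisable hemiketal carbon) and the α-carbon of the furanone C-3 ketone (nucleophilic as the 3-hydroxybenzofuran enol). It lies 1,5 to the O-7–CH2Ar hydrogens, whose carbon is a latent p-alkoxybenzyl/oxocarbenium centre, so hydride can pass from that CH2 to the spiro carbon and the two carbons then bond.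
3. 17 ⇐ Rubottom oxidation of 15 ⇐ Negishi coupling (C-8–C-2 bond) of 8-bromoflavan 9 with the 3-silyloxybenzofuran-2-ylzinc reagent 14.
4. 9 ⇐ bromination at C-8 ⇐ Mitsunobu closure of the chroman ring ⇐ CBS reduction ⇐ retro-chalcone from 2,4,6-trihydroxybenzaldehyde, 4-(benzyloxy)benzyl chloride and 4'-(benzyloxy)acetophenone.
5. Ring order: chroman ring (step 5); benzofuranone ring (bought, carried through); dihydrofuran ring last (step 11).

Key step: step 11

Assumption: PBB = 4-(benzyloxy)benzyl; the sense of induction of the chiral acid in step 11 cannot be predicted with confidence, so whichever antipode proves to be the matched one is to be used.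

## Route

Step 1
Reactants: 1 2,4,6-trihydroxybenzaldehyde; 2 4-(benzyloxy)benzyl chloride (2.1 equiv)
Product: 3 4,6-bis(PBB-oxy)-2-hydroxybenzaldehyde
Conditions: K2CO3, DMF, rt
Reagents that add atoms: none
Why: Williamson etherification should take the para-OH and one ortho-OH, the last ortho-OH being held back by its hydrogen bond to the formyl oxygen.

Step 2
Reactants: 3 4,6-bis(PBB-oxy)-2-hydroxybenzaldehyde; 4 4'-(benzyloxy)acetophenone
Product: 5 (E)-retro-chalcone
Conditions: KOH (50% aq.), EtOH–THF, rt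
Reagents that add atoms: none
Why: Claisen–Schmidt condensation in which only the acetophenone can enolise and the aldehyde cannot, the conjugated E-enone being the thermodynamic product.

Step 3
Reactants: 5 (E)-retro-chalcone
Product: 6 1-(4-benzyloxyphenyl)-3-aryl-propan-1-one
Conditions: H2 (4 atm), RhCl(PPh3)3 (5 mol %), toluene–EtOH, 40 °C
Reagents that add atoms: none
Why: Homogeneous rhodium-catalysed hydrogenation should saturate only the enone C=C, leaving the aryl ketone and all benzylic ethers untouched.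

Step 4
Reactants: 6 1-(4-benzyloxyphenyl)-3-aryl-propan-1-one
Product: 7 (1R)-1-(4-benzyloxyphenyl)-3-aryl-propan-1-ol
Conditions: (S)-2-methyl-CBS-oxazaborolidine (20 mol %), BH3·SMe2 (2.2 equiv), THF, −20 °C
Reagents that add atoms: none
Why: Corey–Bakshi–Shibata reduction, in which the (S)-catalyst differentiates the aryl (large) from the CH2CH2Ar (small) substituent and should give the (R)-carbinol, the free phenol being carried as its borate.

Step 5
Reactants: 7 (1R)-1-(4-benzyloxyphenyl)-3-aryl-propan-1-ol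
Product: 8 (2S)-4'-O-benzyl-5,7-di-O-PBB-flavan
Conditions: PPh3, DIAD, THF, 0 °C to rt
Reagents that add atoms: none
Why: Intramolecular Mitsunobu etherification (6-exo-tet) closes the chroman ring by SN2 attack of the phenol with inversion, turning the (R)-carbinol into the (S)-configured flavan C-2.

Step 6
Reactants: 8 (2S)-4'-O-benzyl-5,7-di-O-PBB-flavan
Product: 9 (2S)-8-bromo-4'-O-benzyl-5,7-di-O-PBB-flavan
Conditions: NBS (1.0 equiv), CH2Cl2, −78 to 0 °C
Reagents that add atoms: N-bromosuccinimide, O=C1CCC(=O)N1Br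
Why: Electrophilic aromatic bromination of the trioxygenated ring A should go to C-8, flanked by the tied-back ring oxygen, and not to C-6 between two bulky benzylic ethers, as is usual for 5,7-di-O-benzyl flavans.

Step 7
Reactants: 10 4,6-dihydroxybenzofuran-3(2H)-one
Product: 11 4,6-bis(benzyloxy)benzofuran-3(2H)-one
Conditions: BnBr (2.1 equiv), K2CO3, DMF, rt
Reagents that add atoms: benzyl bromide, BrCc1ccccc1
Why: Williamson O-benzylation of the two phenols under weak-base conditions.

Step 8
Reactants: 11 4,6-bis(benzyloxy)benzofuran-3(2H)-one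
Product: 12 4,6-bis(benzyloxy)-3-(triisopropylsilyloxy)benzofuran
Conditions: TIPSOTf, Et3N, CH2Cl2, 0 °C
Reagents that add atoms: triisopropylsilyl trifluoromethanesulfonate, CC(C)[Si](OS(=O)(=O)C(F)(F)F)(C(C)C)C(C)C
Why: Soft enolisation and O-silylation of the ketone, driven by formation of the aromatic furan, masks the ketone and leaves C-2–H as the only acidic position.

Step 9
Reactants: 12 4,6-bis(benzyloxy)-3-(triisopropylsilyloxy)benzofuran; 9 (2S)-8-bromo-4'-O-benzyl-5,7-di-O-PBB-flavan
Product: 15 2-(flavan-8-yl)-3-silyloxybenzofuran, via 2-lithiobenzofuran 13 (not isolated), via benzofuran-2-ylzinc chloride 14 (not isolated)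
Conditions: n-BuLi, THF, −78 °C; ZnCl2, −78 °C to rt; then 9, Pd2(dba)3 (2.5 mol %), XPhos (10 mol %), THF, 60 °C
Reagents that add atoms: none
Why: Negishi coupling, in which C-2 lithiation α to the furan oxygen and transmetalation give a small five-ring heteroarylzinc that a bulky biarylphosphine palladium catalyst should join to the di-ortho-oxygenated bromide, fixing the C-8–C-2 bond without regiochemical ambiguity.

Step 10
Reactants: 15 2-(flavan-8-yl)-3-silyloxybenzofuran
Product: 17 2-(flavan-8-yl)-2-hydroxybenzofuran-3(2H)-one, via 2-silyloxy ketone 16 (not isolated)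
Conditions: DMDO, acetone–CH2Cl2, −78 to 0 °C; then HF·pyridine, pyridine, THF, 0 °C
Reagents that add atoms: dimethyldioxirane, CC1(C)OO1
Why: Rubottom oxidation (epoxidation of the electron-rich enol ether, epoxide opening with 1,4-silyl shift) followed by buffered fluoride desilylation should give the hemiketal as a C-2 epimer mixture, which is inconsequential because C-2 is planarised in the next step.

Step 11
Reactants: 17 2-(flavan-8-yl)-2-hydroxybenzofuran-3(2H)-one
Product: 21 protected daphnodorin C, via benzofuranylium ion 18 (not isolated), via oxocarbenium ion 19 (not isolated), via enol 20 (not isolated)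
Conditions: 3,3'-bis(2,4,6-triisopropylphenyl)-1,1'-binaphthyl-2,2'-diyl N-triflylphosphoramide (10 mol %; the antipode that gives the (S) spiro carbon), 5 Å molecular sieves, toluene, −40 to 0 °C
Reagents that add atoms: none
Why: Proposed new method: the acid ionises the hemiketal to the 3-oxobenzofuran-2-ylium ion 18 (stabilised by the trioxygenated ring A and paired with the chiral phosphoramide anion), a 1,5-hydride shift from the O-7 benzylic CH2 through a six-membered transition state moves the charge to the aryl-oxocarbenium (p-alkoxybenzyl) ion 19 and leaves C-2 as an enolisable CH, and the aromatic 3-hydroxybenzofuran enol 20 then bonds through C-2 to the cationic carbon. The closest known reaction types are the acid-catalysed 1,5-hydride-transfer/cyclisation (internal redox) cascades of benzylic ethers and amines ortho to a cationic acceptor, which run enantioselectively under chiral phosphoric acids, and the rhodium-carbene 1,5-C–H insertion of 2-(benzyloxy)aryl diazo compounds to 2-aryl-2,3-dihydrobenzofurans; new here is that an α-keto carbenium ion replaces the carbene and that hydride acceptor and nucleophile are the same carbon. The dihydrofuran closes in 5-exo-trig mode (enol carbon onto the exocyclic C=C of the quinoid form of the cation), which can equally be read as a disrotatory six-electron 1,5-electrocyclisation of the C-2–C-8=C-7–O-7=CH dipole. The spiro centre is set by the chiral counter-anion, which is hydrogen-bonded to the enol OH and ion-paired with the oxocarbenium ion and so fixes the face of the enol and the helical sense of the closing dipole, while the CH(Ar) centre follows from the geometry of closure: the E-oxocarbenium ion keeps its aryl group outside and the enol oxygen turns inward toward the cationic carbon, which places the aryl group cis to the furanone ring oxygen as in the target, the arrangement also expected to be the more stable one. Chemoselectivity rests on geometry, since only the O-7 benzylic hydrogens are 1,5 to C-2 (the O-5 ether is para and the chroman C-2–H is held anti to C-8 by its ring), and O-closure of the enol to a seven-membered acetal is reversible under the acid. The sieves take up the water so that the oxocarbenium ion is not hydrolysed.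

Step 12
Reactants: 21 protected daphnodorin C
Product: 22 daphnodorin C
Conditions: H2 (1 atm), Pd/C, THF–MeOH, rt
Reagents that add atoms: none
Why: Hydrogenolysis should cleave the four benzyl aryl ethers and both O–CH2 bonds of the 5-O-PBB group, while the two ring benzylic C–O bonds (flavan C-2 and the dihydrofuran CHAr next to the quaternary carbon) are secondary, hindered and slower, and no stereocentre is touched.

## Compound list

1 | 2,4,6-trihydroxybenzaldehyde | O=Cc1c(O)cc(O)cc1O | starting material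
2 | 4-(benzyloxy)benzyl chloride (PBB-Cl) | ClCc1ccc(OCc2ccccc2)cc1 | starting material
3 | 4,6-bis{[4-(benzyloxy)benzyl]oxy}-2-hydroxybenzaldehyde | O=Cc1c(O)cc(OCc2ccc(OCc3ccccc3)cc2)cc1OCc1ccc(OCc2ccccc2)cc1 | intermediate
4 | 1-[4-(benzyloxy)phenyl]ethanone (4'-(benzyloxy)acetophenone) | CC(=O)c1ccc(OCc2ccccc2)cc1 | starting material
5 | (E)-1-[4-(benzyloxy)phenyl]-3-(4,6-bis{[4-(benzyloxy)benzyl]oxy}-2-hydroxyphenyl)prop-2-en-1-one | O=C(/C=C/c1c(O)cc(OCc2ccc(OCc3ccccc3)cc2)cc1OCc1ccc(OCc2ccccc2)cc1)c1ccc(OCc2ccccc2)cc1 | intermediate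
6 | 1-[4-(benzyloxy)phenyl]-3-(4,6-bis{[4-(benzyloxy)benzyl]oxy}-2-hydroxyphenyl)propan-1-one | O=C(CCc1c(O)cc(OCc2ccc(OCc3ccccc3)cc2)cc1OCc1ccc(OCc2ccccc2)cc1)c1ccc(OCc2ccccc2)cc1 | intermediate
7 | (1R)-1-[4-(benzyloxy)phenyl]-3-(4,6-bis{[4-(benzyloxy)benzyl]oxy}-2-hydroxyphenyl)propan-1-ol | O[C@H](CCc1c(O)cc(OCc2ccc(OCc3ccccc3)cc2)cc1OCc1ccc(OCc2ccccc2)cc1)c1ccc(OCc2ccccc2)cc1 | intermediate
8 | (2S)-2-[4-(benzyloxy)phenyl]-5,7-bis{[4-(benzyloxy)benzyl]oxy}chroman (protected flavan) | O(Cc1ccc(OCc2ccccc2)cc1)c1cc(OCc2ccc(OCc3ccccc3)cc2)c2c(c1)O[C@H](c1ccc(OCc3ccccc3)cc1)CC2 | intermediate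
9 | (2S)-8-bromo-2-[4-(benzyloxy)phenyl]-5,7-bis{[4-(benzyloxy)benzyl]oxy}chroman | O(Cc1ccc(OCc2ccccc2)cc1)c1cc(OCc2ccc(OCc3ccccc3)cc2)c2c(c1Br)O[C@H](c1ccc(OCc3ccccc3)cc1)CC2 | intermediate
10 | 4,6-dihydroxybenzofuran-3(2H)-one | O=C1COc2cc(O)cc(O)c12 | starting material
11 | 4,6-bis(benzyloxy)benzofuran-3(2H)-one | O=C1COc2cc(OCc3ccccc3)cc(OCc3ccccc3)c12 | intermediate
12 | 4,6-bis(benzyloxy)-3-[(triisopropylsilyl)oxy]benzofuran | CC(C)[Si](Oc1coc2cc(OCc3ccccc3)cc(OCc3ccccc3)c12)(C(C)C)C(C)C | intermediate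
13 | 2-lithio derivative of 12 (not isolated) | [Li]c1oc2cc(OCc3ccccc3)cc(OCc3ccccc3)c2c1O[Si](C(C)C)(C(C)C)C(C)C | intermediate
14 | [4,6-bis(benzyloxy)-3-(triisopropylsilyloxy)benzofuran-2-yl]zinc chloride (not isolated) | Cl[Zn]c1oc2cc(OCc3ccccc3)cc(OCc3ccccc3)c2c1O[Si](C(C)C)(C(C)C)C(C)C | intermediate
15 | 4,6-bis(benzyloxy)-2-[(2S)-2-(4-benzyloxyphenyl)-5,7-bis{[4-(benzyloxy)benzyl]oxy}chroman-8-yl]-3-[(triisopropylsilyl)oxy]benzofuran | CC(C)[Si](Oc1c(-c2c(OCc3ccc(OCc4ccccc4)cc3)cc(OCc3ccc(OCc4ccccc4)cc3)c3c2O[C@H](c2ccc(OCc4ccccc4)cc2)CC3)oc2cc(OCc3ccccc3)cc(OCc3ccccc3)c12)(C(C)C)C(C)C | intermediate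
16 | 2-(triisopropylsilyloxy) ketone: as 17 but with OSi(i-Pr)3 in place of OH at C-2 (C-2 epimers; not isolated) | O=C1c2c(OCc3ccccc3)cc(OCc3ccccc3)cc2OC1(O[Si](C(C)C)(C(C)C)C(C)C)c1c(OCc2ccc(OCc3ccccc3)cc2)cc(OCc2ccc(OCc3ccccc3)cc2)c2c1O[C@H](c1ccc(OCc3ccccc3)cc1)CC2 | intermediate
17 | 4,6-bis(benzyloxy)-2-[(2S)-2-(4-benzyloxyphenyl)-5,7-bis{[4-(benzyloxy)benzyl]oxy}chroman-8-yl]-2-hydroxybenzofuran-3(2H)-one (hemiketal, C-2 epimers) | O=C1c2c(OCc3ccccc3)cc(OCc3ccccc3)cc2OC1(O)c1c(OCc2ccc(OCc3ccccc3)cc2)cc(OCc2ccc(OCc3ccccc3)cc2)c2c1O[C@H](c1ccc(OCc3ccccc3)cc1)CC2 | intermediate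
18 | 3-oxobenzofuran-2-ylium ion from 17 by loss of hydroxide (cation of the chiral ion pair; not isolated) | O=C1c2c(OCc3ccccc3)cc(OCc3ccccc3)cc2O[C+]1c1c(OCc2ccc(OCc3ccccc3)cc2)cc(OCc2ccc(OCc3ccccc3)cc2)c2c1O[C@H](c1ccc(OCc3ccccc3)cc1)CC2 | intermediate
19 | 2-H benzofuranone carrying the O-7 aryl-oxocarbenium ion O-7=CH–C6H4–OBn after the 1,5-hydride shift (not isolated) | O=C1c2c(OCc3ccccc3)cc(OCc3ccccc3)cc2OC1c1c([O+]=Cc2ccc(OCc3ccccc3)cc2)cc(OCc2ccc(OCc3ccccc3)cc2)c2c1O[C@H](c1ccc(OCc3ccccc3)cc1)CC2 | intermediate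
20 | 3-hydroxybenzofuran (enol) tautomer of 19 (not isolated) | Oc1c(-c2c([O+]=Cc3ccc(OCc4ccccc4)cc3)cc(OCc3ccc(OCc4ccccc4)cc3)c3c2O[C@H](c2ccc(OCc4ccccc4)cc2)CC3)oc2cc(OCc3ccccc3)cc(OCc3ccccc3)c12 | intermediate
21 | protected daphnodorin C: furanone 4,6-di-O-benzyl, both 4-hydroxyphenyl rings O-benzyl, flavan 5-O-[4-(benzyloxy)benzyl]; spiro carbon (S), adjacent CHAr (S), flavan C-2 (S) | O=C1c2c(OCc3ccccc3)cc(OCc3ccccc3)cc2O[C@]12c1c(cc(OCc3ccc(OCc4ccccc4)cc3)c3c1O[C@H](c1ccc(OCc4ccccc4)cc1)CC3)O[C@H]2c1ccc(OCc3ccccc3)cc1 | intermediate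
22 | daphnodorin C; spiro carbon (S), adjacent CHAr (S), flavan C-2 (S) | O=C1c2c(O)cc(O)cc2O[C@]12c1c(cc(O)c3c1O[C@H](c1ccc(O)cc1)CC3)O[C@H]2c1ccc(O)cc1 | target

## Step count and risks

Total step count: 12. Longest linear sequence: 10 steps (steps 1–6 and 9–12).

Steps most likely to fail:

1. Step 11 (Proposed new method). Acid-induced loss of the 4-(benzyloxy)benzyl ethers or an aryl (α-ketol) shift of the hemiketal may outrun ionisation and hydride shift, and face selectivity at the spiro carbon may be poor. Fallback with known chemistry, setting out from 15: a Mukaiyama aldol addition of the silyl enol ether to 4-(benzyloxy)benzaldehyde (BF3·OEt2, CH2Cl2, −78 °C) should give the quaternary β-hydroxy ketone F1 as an isomer mixture. Treatment with TFA (10 vol % in CH2Cl2) and pentamethylbenzene at 0 °C should remove both PBB ethers, ionise the p-alkoxybenzylic alcohol and let O-7 close the dihydrofuran by SN1 etherification, giving the 5-hydroxy tetra-O-benzyl spiro compound F2. The spiro epimers are diastereomers because of flavan C-2 and would be separated by chromatography, the CHAr centre being free to equilibrate under the acid. Hydrogenolysis under the conditions of step 12 then comes back to the route at 22.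

2. Step 9. Slow oxidative addition and transmetalation at the di-ortho-oxygenated bromide, protodemetalation of the zinc reagent, or O-to-C silyl migration in the lithio species may stall the coupling. Fallback setting out from 11 and 9: a palladium-catalysed ketone α-arylation (Pd2(dba)3, P(t-Bu)3, NaOt-Bu, THF, 50 °C) should give the 2-arylbenzofuranone F3 directly. O-silylation (TIPSOTf, Et3N, CH2Cl2) then comes back to the route at 15.

3. Step 5. Partial ionisation of the p-alkoxybenzylic oxyphosphonium intermediate (SN1 leakage) may erode the configuration at flavan C-2. Fallback setting out from 6: acid-catalysed cyclodehydration (PPTS, toluene, 80 °C, 4 Å sieves) should give the 2-aryl-4H-chromene F4. Asymmetric hydrogenation of this enol ether with a chiral iridium N,P-ligand complex of the type [Ir(cod)(PHOX)]BArF (H2 50 bar, CH2Cl2; ligand antipode chosen for the S product) sets C-2 by catalyst control and comes back to the route at 8.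

## Further compounds

F1 | step 11 | 4,6-bis(benzyloxy)-2-{[4-(benzyloxy)phenyl](hydroxy)methyl}-2-[(2S)-2-(4-benzyloxyphenyl)-5,7-bis{[4-(benzyloxy)benzyl]oxy}chroman-8-yl]benzofuran-3(2H)-one (isomer mixture at the two new centres) | O=C1c2c(OCc3ccccc3)cc(OCc3ccccc3)cc2OC1(C(O)c1ccc(OCc2ccccc2)cc1)c1c(OCc2ccc(OCc3ccccc3)cc2)cc(OCc2ccc(OCc3ccccc3)cc2)c2c1O[C@H](c1ccc(OCc3ccccc3)cc1)CC2
F2 | step 11 | tetra-O-benzyl daphnodorin C with free flavan 5-OH (furanone 4,6-di-O-benzyl, both 4-hydroxyphenyl rings O-benzyl) | O=C1c2c(OCc3ccccc3)cc(OCc3ccccc3)cc2O[C@]12c1c(cc(O)c3c1O[C@H](c1ccc(OCc4ccccc4)cc1)CC3)O[C@H]2c1ccc(OCc3ccccc3)cc1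
F3 | step 9 | 4,6-bis(benzyloxy)-2-[(2S)-2-(4-benzyloxyphenyl)-5,7-bis{[4-(benzyloxy)benzyl]oxy}chroman-8-yl]benzofuran-3(2H)-one (C-2 epimers) | O=C1c2c(OCc3ccccc3)cc(OCc3ccccc3)cc2OC1c1c(OCc2ccc(OCc3ccccc3)cc2)cc(OCc2ccc(OCc3ccccc3)cc2)c2c1O[C@H](c1ccc(OCc3ccccc3)cc1)CC2
F4 | step 5 | 2-[4-(benzyloxy)phenyl]-5,7-bis{[4-(benzyloxy)benzyl]oxy}-4H-chromene | O(Cc1ccc(OCc2ccccc2)cc1)c1cc(OCc2ccc(OCc3ccccc3)cc2)c2c(c1)OC(c1ccc(OCc3ccccc3)cc1)=CC2
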